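## Retrosynthetic overview

1. Last step: one acidic fluoride treatment strips all silicon from a 4‑silyloxy‑2H‑chromene that already carries the full skeleton and the C2 stereocentre.
2. Key disconnection C2–C1′: a C2 homoenolate of the chroman‑4‑one (a 4‑silyloxyallyl nickel species from a chromone, zerovalent nickel and Et3SiCl) is joined to the ring B aryl bromide. Both carbons are electrophilic by nature, and the chiral ligand on nickel sets C2 (S) as the bond forms.
3. Ring B bromide: site‑selective Mukaiyama hydration of the distal alkene of a geranyl chain, which is placed on 4‑bromophenol by ortho‑C‑alkylation with geranyl bromide (E‑alkene bought).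
4. Chromone: 2,4,6‑trihydroxyacetophenone plus one carbon from HC(OEt)3.
5. Ring order: rings A and B are bought as benzenes; the pyranone ring is closed first (step 1); no ring is formed afterwards.

Assumption: in step 6 the ligand antipode used is whichever is found to give the 2S product; it is written as (S,S) for definiteness.

## Route

Step 1
Reactants: 1 2,4,6‑trihydroxyacetophenone
Product: 3 5,7‑dihydroxy‑4H‑chromen‑4‑one, via 4‑ethoxy‑5,7‑dihydroxychromenylium perchlorate 2 (not isolated)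
Conditions: HC(OEt)3 (excess), 70% HClO4 (1.1 equiv), rt, 12 h; then H2O, 90 °C
Reagents that add atoms: triethyl orthoformate, CCOC(OCC)OCC
Why: Orthoester–perchloric acid chromone synthesis: the acetyl methyl is formylated by the orthoester‑derived carbenium ion, the ortho‑hydroxyl closes the 4‑ethoxypyrylium salt, and hot water hydrolyses it to the pyranone; the symmetric triol can give only one regioisomer.

Step 2
Reactants: 3 5,7‑dihydroxy‑4H‑chromen‑4‑one
Product: 4 5,7‑bis(tert‑butyldimethylsilyloxy)‑4H‑chromen‑4‑one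
Conditions: TBSCl (2.6 equiv), imidazole (5 equiv), DMAP (cat.), DMF, 40 °C
Reagents that add atoms: tert‑butyldimethylsilyl chloride, CC(C)(C)[Si](C)(C)Cl
Why: Imidazole‑mediated silyl ether formation; excess reagent and gentle warming are used because the 5‑OH is hydrogen‑bonded to the carbonyl.

Step 3
Reactants: 5 4‑bromophenol; 6 geranyl bromide, (2E)‑1‑bromo‑3,7‑dimethylocta‑2,6‑diene
Product: 7 4‑bromo‑2‑[(2E)‑3,7‑dimethylocta‑2,6‑dien‑1‑yl]phenol
Conditions: NaH (1.0 equiv), toluene, 0 °C → rt; then 6 (1.0 equiv), rt → 50 °C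
Reagents that add atoms: none
Why: Ortho‑C‑allylation of a sodium phenoxide in a non‑polar solvent (SN2 at the primary allylic carbon): tight ion pairing shields oxygen, the para position is blocked by bromine, and the E‑alkene is not touched.

Step 4
Reactants: 7 4‑bromo‑2‑[(2E)‑3,7‑dimethylocta‑2,6‑dien‑1‑yl]phenol
Product: 8 {4‑bromo‑2‑[(2E)‑3,7‑dimethylocta‑2,6‑dien‑1‑yl]phenoxy}(tert‑butyl)dimethylsilane
Conditions: TBSCl (1.2 equiv), imidazole (2.5 equiv), DMF, rt
Reagents that add atoms: tert‑butyldimethylsilyl chloride, CC(C)(C)[Si](C)(C)Cl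
Why: Standard silyl ether protection; it removes the phenolic O–H, which would otherwise quench the radical chain of the next step.

Step 5
Reactants: 8 {4‑bromo‑2‑[(2E)‑3,7‑dimethylocta‑2,6‑dien‑1‑yl]phenoxy}(tert‑butyl)dimethylsilane
Product: 10 (6E)‑8‑[5‑bromo‑2‑(tert‑butyldimethylsilyloxy)phenyl]‑2,6‑dimethyloct‑6‑en‑2‑ol, via tertiary hydroperoxide 9 (not isolated)
Conditions: Co(acac)2 (20 mol%), PhSiH3 (1.2 equiv), O2 (1 atm), THF–iPrOH, rt, stopped when 8 is consumed; then PPh3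
Reagents that add atoms: dioxygen, O=O
Why: Mukaiyama hydration (cobalt hydride hydrogen‑atom transfer, Markovnikov): the distal isopropylidene alkene, remote from the bulky ortho‑silyloxybenzyl group, takes the hydrogen atom faster, the tertiary radical is trapped by O2 and PPh3 reduces the hydroperoxide; no stereocentre is formed.

Step 6
Reactants: 4 5,7‑bis(tert‑butyldimethylsilyloxy)‑4H‑chromen‑4‑one; 10 (6E)‑8‑[5‑bromo‑2‑(tert‑butyldimethylsilyloxy)phenyl]‑2,6‑dimethyloct‑6‑en‑2‑ol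
Product: 11 (6E)‑8‑{5‑[(2S)‑5,7‑bis(tert‑butyldimethylsilyloxy)‑4‑(triethylsilyloxy)‑2H‑chromen‑2‑yl]‑2‑(tert‑butyldimethylsilyloxy)phenyl}‑2,6‑dimethyloct‑6‑en‑2‑ol
Conditions: NiBr2·glyme (10 mol%), (S,S)‑iPr‑BiOX [(4S,4′S)‑4,4′‑diisopropyl‑2,2′‑bis(2‑oxazoline)] (12 mol%), Mn powder (3 equiv), Et3SiCl (1.5 equiv), 10 (1.3 equiv), DMF, 25 °C
Reagents that add atoms: chlorotriethylsilane, CC[Si](CC)(CC)Cl
Why: Proposed new method: a Weix‑type nickel‑catalysed reductive conjugate arylation run with a chiral ligand, in which zerovalent nickel, chromone 4 and Et3SiCl undergo oxidative addition to a 4‑silyloxy‑2H‑chromen‑2‑yl (siloxyallyl) complex of divalent nickel, that is a C2 homoenolate of the chromanone; after reduction by Mn this captures aryl bromide 10 and reductively eliminates at the secondary C2 terminus (C4 would give a quaternary centre) inside the C2‑symmetric bis(oxazoline) pocket, so two natively electrophilic carbons are joined and the S configuration is fixed in the same event; the closest known chemistry is the racemic nickel/Mn/chlorosilane reductive conjugate addition of aryl halides to enones through siloxyallylnickel intermediates, nickel/bis(oxazoline) enantioselective cross‑electrophile couplings, and the asymmetric conjugate arylation of chromones with aryl–metal species; the unbased Et3SiCl leaves the hindered tertiary alcohol free.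

Step 7
Reactants: 11 (6E)‑8‑{5‑[(2S)‑5,7‑bis(tert‑butyldimethylsilyloxy)‑4‑(triethylsilyloxy)‑2H‑chromen‑2‑yl]‑2‑(tert‑butyldimethylsilyloxy)phenyl}‑2,6‑dimethyloct‑6‑en‑2‑ol
Product: 12 (2S)‑5,7‑dihydroxy‑2‑{4‑hydroxy‑3‑[(2E)‑7‑hydroxy‑3,7‑dimethyloct‑2‑en‑1‑yl]phenyl}‑2,3‑dihydro‑4H‑chromen‑4‑one
Conditions: HF·pyridine (excess), pyridine, THF, 0 °C → rt
Reagents that add atoms: none
Why: Acidic fluoride desilylation: the enol silane is cleaved by C3 protonation to the ketone and the three aryl silyl ethers fall off without any base, so the retro‑oxa‑Michael pathway that racemises 5‑ and 4′‑hydroxyflavanones is never opened, and the buffered medium spares the tertiary alcohol and the alkene.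

## Compound list

1 | 2,4,6‑trihydroxyacetophenone | CC(=O)c1c(O)cc(O)cc1O | starting material
2 | 4‑ethoxy‑5,7‑dihydroxychromenylium perchlorate | CCOc1cc[o+]c2cc(O)cc(O)c12.[O-]Cl(=O)(=O)=O | intermediate
3 | 5,7‑dihydroxy‑4H‑chromen‑4‑one | O=c1ccoc2cc(O)cc(O)c12 | intermediate
4 | 5,7‑bis(tert‑butyldimethylsilyloxy)‑4H‑chromen‑4‑one | O=c1ccoc2cc(O[Si](C)(C)C(C)(C)C)cc(O[Si](C)(C)C(C)(C)C)c12 | intermediate
5 | 4‑bromophenol | Oc1ccc(Br)cc1 | starting material
6 | geranyl bromide, (2E)‑1‑bromo‑3,7‑dimethylocta‑2,6‑diene | C/C(=C\CBr)CCC=C(C)C | starting material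
7 | 4‑bromo‑2‑[(2E)‑3,7‑dimethylocta‑2,6‑dien‑1‑yl]phenol | C/C(=C\Cc1cc(Br)ccc1O)CCC=C(C)C | intermediate
8 | {4‑bromo‑2‑[(2E)‑3,7‑dimethylocta‑2,6‑dien‑1‑yl]phenoxy}(tert‑butyl)dimethylsilane | C/C(=C\Cc1cc(Br)ccc1O[Si](C)(C)C(C)(C)C)CCC=C(C)C | intermediate
9 | (6E)‑8‑[5‑bromo‑2‑(tert‑butyldimethylsilyloxy)phenyl]‑2,6‑dimethyloct‑6‑en‑2‑yl hydroperoxide | C/C(=C\Cc1cc(Br)ccc1O[Si](C)(C)C(C)(C)C)CCCC(C)(C)OO | intermediate
10 | (6E)‑8‑[5‑bromo‑2‑(tert‑butyldimethylsilyloxy)phenyl]‑2,6‑dimethyloct‑6‑en‑2‑ol | C/C(=C\Cc1cc(Br)ccc1O[Si](C)(C)C(C)(C)C)CCCC(C)(C)O | intermediate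
11 | (6E)‑8‑{5‑[(2S)‑5,7‑bis(tert‑butyldimethylsilyloxy)‑4‑(triethylsilyloxy)‑2H‑chromen‑2‑yl]‑2‑(tert‑butyldimethylsilyloxy)phenyl}‑2,6‑dimethyloct‑6‑en‑2‑ol | C/C(=C\Cc1cc([C@@H]2C=C(O[Si](CC)(CC)CC)c3c(O[Si](C)(C)C(C)(C)C)cc(O[Si](C)(C)C(C)(C)C)cc3O2)ccc1O[Si](C)(C)C(C)(C)C)CCCC(C)(C)O | intermediate
12 | (2S)‑5,7‑dihydroxy‑2‑{4‑hydroxy‑3‑[(2E)‑7‑hydroxy‑3,7‑dimethyloct‑2‑en‑1‑yl]phenyl}‑2,3‑dihydro‑4H‑chromen‑4‑one | C/C(=C\Cc1cc([C@@H]2CC(=O)c3c(O)cc(O)cc3O2)ccc1O)CCCC(C)(C)O | target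

## Step count and risk

Total steps: 7. Longest linear sequence: 5 (steps 3, 4, 5, 6, 7, from 4‑bromophenol).

Most likely to fail, step 6. The electron‑rich chromone may be slow to form the allylnickel species, biaryl homocoupling competes, and the enantioselectivity is untested. The fallback sets out from 10 and comes back to the route at 12. Bromide 10 is treated with n‑BuLi (2.2 equiv, THF, −78 °C; the first equivalent takes the alcohol proton), B(OiPr)3 and aqueous NH4Cl to give {4‑(tert‑butyldimethylsilyloxy)‑3‑[(2E)‑7‑hydroxy‑3,7‑dimethyloct‑2‑en‑1‑yl]phenyl}boronic acid F1. This aryl nucleophile is then added to chromone 4 in normal polarity by asymmetric conjugate addition with Pd(OCOCF3)2 and t‑Bu‑PyOX (NH4PF6, H2O, ClCH2CH2Cl, 60 °C; ligand antipode chosen for 2S). The product is (2S)‑5,7‑bis(tert‑butyldimethylsilyloxy)‑2‑{4‑(tert‑butyldimethylsilyloxy)‑3‑[(2E)‑7‑hydroxy‑3,7‑dimethyloct‑2‑en‑1‑yl]phenyl}‑2,3‑dihydro‑4H‑chromen‑4‑one F2, which is desilylated with HF·pyridine as in step 7 to reach 12.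

Second, step 5. The two trisubstituted alkenes may not be differentiated well enough, giving diol or the wrong hydrate. The fallback sets out from 5 and comes back at 10, with the hydration done before the chain meets the arene. Geranyl acetate F3, whose proximal alkene is deactivated by the allylic acetate, is hydrated at the distal alkene by oxymercuration–demercuration (Hg(OAc)2, THF–H2O; then NaBH4, aq NaOH) to (2E)‑7‑hydroxy‑3,7‑dimethyloct‑2‑en‑1‑yl acetate F4. Methanolysis (K2CO3, MeOH) gives (2E)‑3,7‑dimethyloct‑2‑ene‑1,7‑diol F5. Selective activation of the primary allylic alcohol (MsCl, Et3N, CH2Cl2, −40 °C; then LiBr, THF) gives (6E)‑8‑bromo‑2,6‑dimethyloct‑6‑en‑2‑ol F6. The sodium phenoxide of 5 (NaH, toluene) is ortho‑C‑alkylated with it to 4‑bromo‑2‑[(2E)‑7‑hydroxy‑3,7‑dimethyloct‑2‑en‑1‑yl]phenol F7, and TBSCl/imidazole silylates only the phenol to give 10.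

Third, step 3. O‑alkylation, dialkylation and SN2′ products lower the yield of the ortho‑C‑alkylation. The fallback sets out from 5 and comes back at 8, making the aryl–allyl bond from an aryl metal instead of a phenoxide. Phenol 5 is iodinated ortho to the hydroxyl (N‑iodosuccinimide, TsOH cat., MeCN) to 4‑bromo‑2‑iodophenol F8 and silylated (TBSCl, imidazole, DMF) to (4‑bromo‑2‑iodophenoxy)(tert‑butyl)dimethylsilane F9. Selective iodine–magnesium exchange (iPrMgCl·LiCl, THF, −40 °C), transmetallation with ZnCl2 and Negishi allyl–aryl coupling with geranyl bromide 6 under Pd(PPh3)4 (0 °C → rt; attack at the less hindered allyl terminus with the E geometry kept) give 8 directly.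

## Further compounds

F1 | step 6 | {4‑(tert‑butyldimethylsilyloxy)‑3‑[(2E)‑7‑hydroxy‑3,7‑dimethyloct‑2‑en‑1‑yl]phenyl}boronic acid | C/C(=C\Cc1cc(B(O)O)ccc1O[Si](C)(C)C(C)(C)C)CCCC(C)(C)O
F2 | step 6 | (2S)‑5,7‑bis(tert‑butyldimethylsilyloxy)‑2‑{4‑(tert‑butyldimethylsilyloxy)‑3‑[(2E)‑7‑hydroxy‑3,7‑dimethyloct‑2‑en‑1‑yl]phenyl}‑2,3‑dihydro‑4H‑chromen‑4‑one | C/C(=C\Cc1cc([C@@H]2CC(=O)c3c(O[Si](C)(C)C(C)(C)C)cc(O[Si](C)(C)C(C)(C)C)cc3O2)ccc1O[Si](C)(C)C(C)(C)C)CCCC(C)(C)O
F3 | step 5 | geranyl acetate | C/C(=C\COC(C)=O)CCC=C(C)C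
F4 | step 5 | (2E)‑7‑hydroxy‑3,7‑dimethyloct‑2‑en‑1‑yl acetate | C/C(=C\COC(C)=O)CCCC(C)(C)O
F5 | step 5 | (2E)‑3,7‑dimethyloct‑2‑ene‑1,7‑diol | C/C(=C\CO)CCCC(C)(C)O
F6 | step 5 | (6E)‑8‑bromo‑2,6‑dimethyloct‑6‑en‑2‑ol | C/C(=C\CBr)CCCC(C)(C)O
F7 | step 5 | 4‑bromo‑2‑[(2E)‑7‑hydroxy‑3,7‑dimethyloct‑2‑en‑1‑yl]phenol | C/C(=C\Cc1cc(Br)ccc1O)CCCC(C)(C)O
F8 | step 3 | 4‑bromo‑2‑iodophenol | Oc1ccc(Br)cc1I
F9 | step 3 | (4‑bromo‑2‑iodophenoxy)(tert‑butyl)dimethylsilane | CC(C)(C)[Si](C)(C)Oc1ccc(Br)cc1I
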